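In the first 10.0 min, the maple run loses 0.00687 M of solid J and the alder run 0.00682 M, so the early pace reads the same at both loadings. The decision for the next run is whether J stays at 0.050 M or is raised to put more Q into solution.

| setting | maple | alder | ash | flask |
|---|---|---|---|---|
| J | 0.034 M | 0.075 M | 0.050 M | 0.050 M |
| G | 0.50 equiv (in portions, 3) | 0.50 equiv (in portions, 3) | 1 equiv (in portions, 3) | 0.500 equiv (in portions, 3) |
| remark | run made earlier; portions every 15 min | run made earlier; portions every 15 min | run made earlier; portions every 15 min | the portions of G follow each other after 15 min, the first at the start |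
| time |  |  |  | 80 min |

| run | time / min | X / % | J / % |
|---|---|---|---|
| maple | 10.0 | 0.9 | 79.8 |
| maple | 20.0 | 1.0 | 68.4 |
| maple | 30.0 | 2.8 | 60.0 |
| maple | 40.0 | 4.3 | 53.8 |
| maple | 50.0 | 4.8 | 50.6 |
| alder | 10.0 | 0.3 | 90.9 |
| alder | 20.0 | 1.7 | 84.6 |
| alder | 30.0 | 1.8 | 80.4 |
| alder | 40.0 | 2.8 | 76.8 |
| alder | 50.0 | 3.6 | 74.1 |
| ash | 10.0 | 1.0 | 86.1 |
| ash | 20.0 | 3.3 | 76.3 |
| ash | 30.0 | 4.6 | 70.5 |
| ash | 40.0 | 7.3 | 64.1 |
| ash | 50.0 | 6.9 | 58.8 |

(standard deviation of a reading: 0.5 percentage points)

- as a solid, counted per litre of solution: J
- the analysis behind the earlier runs scatters by 0.5 percentage points, standard deviation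
- at the start none of J is in solution
- Q means what is dissolved; the solid is not counted in it

- X present at 80 min, in percent of the J charged
- J present at 80 min, in percent of the J charged (only what is still solid)
- Q present at 80 min, in percent of the J charged
- concentration of Z at 80 min, in M

By 50.0 min the J lost reads 0.0168 M in maple, 0.0194 M in alder and 0.0206 M in ash, an order that follows the G charged and not the J charged. A straight line through maple and ash has a slope of 0.115, the J lost for each unit of G charged, both taken as concentrations. Carried back to no G, the same line gives 0.0148 M. This reading is the free level c_Q,free, the dissolved Q that solid J keeps up with no G to take it, its solubility. Alder, which played no part in the line, reads 0.0194 M where the line gives 0.0192 M.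

At the early pace the free level fills in 21.6 min, which is short against 80 min. This reckoning therefore takes Q as standing at c_Q,free by that time, which is 29.7% of the J charged. On this line more J adds solid and not solution, so the flask keeps 0.050 M.

The forecast, holding that “Q tends to about 0.02 M”, gives X 4.5%, J 58.5%, Q 37% and Z 0.021 M. Its Q stands higher than this reckoning's share.

At 80 min the flask gives X 4.39%, J 59.2%, Q 28.6% and Z 0.00220 M. Its Q lies 8.4 percentage points below the forecast, and 0.0143 M of Q is in solution against the free level of 0.0148 M.

    J ⇌ Q, rate k1*(cs1 - [Q]) while solid is left; crystals form when [Q] > cs1 (solubility = 15.0 mM, k = 0.00100 s⁻¹)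
    D ⇌ X + Z (K = 0.0120 M, k = 0.00270 s⁻¹)
    D → E (k = 0.00170 s⁻¹)
    Q + G ⇌ D (K = 4.90 M⁻¹, k = 0.250 M⁻¹ s⁻¹)
    G ⇌ L (K = 63.0, k = 3.40 × 10⁻⁴ s⁻¹)

The neighbouring flask has the same recipe with 0.20 M of J. The free level over that charge gives 7.40% of the J charged, and at the same time the neighbouring flask holds Q at 6.36%. That is 0.0127 M of Q in solution, less than the 0.0143 M of the flask, while solid J in the neighbouring flask stands at 84.7% of its charge.

(The numbers in the tables stem from a simulated flask for substances that don't exist, and the scatter is random.)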